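(The data are simulated on assumed constants, noise included.)

- You want to know whether south or south-west ends with the longer chains. Length is monomer in chains over chains begun, and no reading shows the chains begun, so that count is the thing to reckon.

| setting | Tuesday's | Monday's | south | south-west |
|---|---|---|---|---|
| free monomer | 0.018 M | 0.074 M | 0.050 M | 0.012 M |
| pre-initiator | 0.25 mM | 0.25 mM | 0.25 mM | 0.25 mM |
| impurity | 0.14 mM | 0.14 mM | 0.14 mM | 0.14 mM |
| remark | run made earlier | run made earlier |  |  |
| time |  |  | 8.0 min | 8.0 min |

- Tuesday's (time / min: monomer in chains / %, free monomer / %): 0.500: 0, 101; 1.33: 15, 85; 2.50: 41, 53; 4.00: 69, 26; 6.00: 87, 13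
- Monday's (time / min: monomer in chains / %, free monomer / %): 0.417: 1, 98; 0.833: 10, 86; 1.50: 37, 65; 3.00: 78, 23; 6.00: 94, 6

(scatter of a reading: 2 percentage points)

* which of the two ends with the longer chains by the average number of monomer units in a chain (chains begun, living or dead) ("neither" if they lie within 10%) (south / south-west / neither)
* average number of monomer units in a chain (chains begun, living or dead) at the end, south
* average number of monomer units in a chain (chains begun, living or dead) at the end, south-west

- the average divides the monomer in chains by the number of chains begun, living and dead together
- the earlier runs do not show the number of chains; that part of a forecast is a guess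

- First instants: free monomer hardly moves, with Tuesday's run still reading 101% at 0.500 min. I take this delay as impurity consuming what pre-initiator first releases. That is a guess, and on that guess the count has a ceiling of S = 0.110 mM.
- Middle: go to logarithms. Once chains stop being added, ln(free monomer) falls in a straight line, and at one temperature its slope r (a pseudo-first-order constant) scales with the number of chains. From 1.50 min to 3.00 min, Monday's run reads 0.693 min⁻¹. From 2.50 min to 4.00 min, Tuesday's reads 0.475 min⁻¹, which is less than Monday's. Both slopes carry the scatter.
- Assume Monday's run reached S. The chain yardstick y, chains per unit of slope, is then S over Monday's slope, 9.53 mM·s.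
- End: I assume that r goes as the free monomer charged to a power p, and the two runs give p = 0.267. South-west's charge is lower than either run's, so its slope is an extrapolation. That gives south 0.624 min⁻¹ and south-west 0.426 min⁻¹, so the counts are 0.0991 mM and 0.0677 mM.
- Starting from Tuesday's 26% at 4.00 min and running each slope on to 8.0 min, my reckoning gives south 494 and south-west 169.
- The forecast says south, with 400 and 95, on the grounds of “about four times the monomer and similar chain numbers”. Its south-west is lower than mine.
- The flasks give south, with 509 and 189.

    free monomer + initiator → living end + monomer in chains (k = 1.40 M⁻¹ s⁻¹)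
    free monomer + living end → monomer in chains + living end, rate k2*[living end]*[free monomer] (k = 112 M⁻¹ s⁻¹)
    pre-initiator → initiator (k = 0.0413 s⁻¹)
    initiator + impurity → spent initiator A (k = 1.03 × 10⁵ M⁻¹ s⁻¹)
    2 initiator → spent initiator B (k = 221 M⁻¹ s⁻¹)

- The yardstick on south's simulated free monomer from 4.00 min to 8.00 min gives a slope of 0.652 min⁻¹ and a length of 478. On south-west it gives 0.391 min⁻¹ and 179. In south-west at 2.92 min, initiator's half-life by chain start is 1.3 min, longer than pre-initiator's 0.28 min. At 8.00 min, south-west holds spent initiator B at 2.48 × 10⁻⁵ M against south's 6.26 × 10⁻⁶ M, and living end at 5.88 × 10⁻⁵ M against south's 9.72 × 10⁻⁵ M.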